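**Retrosynthetic overview**

- The target is reached from a fully protected flavone by removing one silyl ether and three allyl ethers. Rings A and B are bought as benzoates, and ring C is the only ring the route forms.
- Ring C is opened at C4–C4a: an intramolecular Friedel–Crafts acylation of an (E)-3-aryloxy-3-aryl-2-methoxyacrylic acid closes it.
- The strategy rests on ring A: O1 on C8a, oxygens on C5 and C7 and the methoxy group on C6 map onto a mirror-symmetric 3,5-bis(allyloxy)-4-methoxyphenol. Its two ortho carbons are identical, so closure can only give the 5,6,7-pattern.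
- The C2–O1 bond of the acid comes from vinylic substitution of an enol triflate by the ring A phenoxide. The triflate comes from acylation of the methyl methoxyacetate enolate by the ring B aroyl chloride.
- Ring B is built from methyl 3-bromo-4-hydroxybenzoate (Claisen rearrangement and cross-metathesis for the prenyl group, B-alkyl Suzuki coupling for the side chain). The (S) centre is bought with the (R)-Roche ester. The ring A phenol comes from methyl 3,5-dihydroxy-4-methoxybenzoate by Dakin oxidation.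

Key step: step 19

Assumption: the enol triflate and the aryloxyacrylates made from it are drawn as the (E)-isomers (ester cis to the sulfonyloxy or aryloxy group), the geometry expected from triflation of the chelated enolate and substitution with retention.

**Side-chain alkene (fragment 1)**

Step 1
Reactants: 1 methyl (2R)-3-hydroxy-2-methylpropanoate
Product: 2 methyl (2R)-3-[(tert-butyldiphenylsilyl)oxy]-2-methylpropanoate
Conditions: TBDPSCl, imidazole, DMF, 0 °C to rt
Reagents that add atoms: tert-butyl(chloro)diphenylsilane, CC(C)(C)[Si](Cl)(c1ccccc1)c1ccccc1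
Why: Imidazole-promoted silylation of a primary alcohol is routine, leaves the stereocentre untouched, and gives a silyl ether that should survive hydride, ylide, aqueous base, 200 °C and the buffered acylation.

Step 2
Reactants: 2 methyl (2R)-3-[(tert-butyldiphenylsilyl)oxy]-2-methylpropanoate
Product: 3 (2S)-3-[(tert-butyldiphenylsilyl)oxy]-2-methylpropan-1-ol
Conditions: i-Bu2AlH (2.5 equiv), CH2Cl2, −78 to 0 °C; aqueous potassium sodium tartrate work-up
Reagents that add atoms: none
Why: Aluminium hydride reduction of the ester to the primary alcohol does not involve the stereocentre (the descriptor becomes S only because the priorities change).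

Step 3
Reactants: 3 (2S)-3-[(tert-butyldiphenylsilyl)oxy]-2-methylpropan-1-ol
Product: 4 (2R)-3-[(tert-butyldiphenylsilyl)oxy]-2-methylpropanal
Conditions: Dess–Martin periodinane, CH2Cl2, 0 °C to rt; crude aldehyde used at once
Reagents that add atoms: none
Why: Dess–Martin oxidation is near-neutral, so the α-branched aldehyde should form without epimerisation if it is not chromatographed or stored.

Step 4
Reactants: 4 (2R)-3-[(tert-butyldiphenylsilyl)oxy]-2-methylpropanal
Product: 5 tert-butyl{[(2S)-2-methylbut-3-en-1-yl]oxy}diphenylsilane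
Conditions: Ph3PCH3Br, KN(SiMe3)2, THF, 0 °C; then 4, −78 to 0 °C
Reagents that add atoms: methyltriphenylphosphonium bromide, [Br-].C[P+](c1ccccc1)(c1ccccc1)c1ccccc1
Why: Wittig methylenation with the non-stabilised ylide at low temperature should outrun enolisation of the aldehyde, so the stereocentre (now allylic, S) is carried through.

**Ring B (fragment 2)**

Step 5
Reactants: 6 methyl 3-bromo-4-hydroxybenzoate
Product: 7 methyl 3-bromo-4-(prop-2-en-1-yloxy)benzoate
Conditions: allyl bromide, K2CO3, acetone, reflux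
Reagents that add atoms: allyl bromide, BrCC=C
Why: Williamson etherification of an acidic para-ester phenol is reliable.

Step 6
Reactants: 7 methyl 3-bromo-4-(prop-2-en-1-yloxy)benzoate
Product: 8 methyl 3-bromo-4-hydroxy-5-(prop-2-en-1-yl)benzoate
Conditions: N,N-diethylaniline, 200 °C
Reagents that add atoms: none
Why: In this aromatic Claisen rearrangement ([3,3] shift, then tautomerisation) the bromine-bearing ortho carbon cannot rearomatise, so the allyl group should end up on C5 only.

Step 7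
Reactants: 8 methyl 3-bromo-4-hydroxy-5-(prop-2-en-1-yl)benzoate
Product: 9 methyl 3-bromo-4-hydroxy-5-(3-methylbut-2-en-1-yl)benzoate
Conditions: second-generation Grubbs catalyst (H2IMes)(PCy3)Cl2Ru=CHPh (3 mol%), 2-methylbut-2-ene (excess), CH2Cl2, 40 °C, sealed
Reagents that add atoms: 2-methylbut-2-ene, CC=C(C)C
Why: Olefin cross-metathesis of the terminal alkene with excess 2-methylbut-2-ene turns allyl into prenyl with loss of propene, and the ruthenium carbene tolerates the free phenol and the aryl bromide.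

Step 8
Reactants: 5 tert-butyl{[(2S)-2-methylbut-3-en-1-yl]oxy}diphenylsilane; 9 methyl 3-bromo-4-hydroxy-5-(3-methylbut-2-en-1-yl)benzoate
Product: 11 methyl 3-[(3S)-4-[(tert-butyldiphenylsilyl)oxy]-3-methylbutyl]-4-hydroxy-5-(3-methylbut-2-en-1-yl)benzoate, via alkylborane 10 (not isolated)
Conditions: 5 (1.5 equiv), 9-BBN dimer (0.7 equiv), THF, 0 °C to rt; then 9 (1.0 equiv), Pd(dppf)Cl2 (5 mol%), 3 M aq. K3PO4 (4 equiv), DMF, 60 °C
Reagents that add atoms: none
Why: In this B-alkyl Suzuki–Miyaura coupling, anti-Markovnikov hydroboration gives the primary alkylborane, which transmetallates to the arylpalladium bromide after activation by phosphate; the alkene is kept in slight excess over B–H so no borane is left for the prenyl group, the phenol is left free because an ortho allyl ether would invite intramolecular Heck cyclisation, and the stereocentre is remote from every bond change.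

Step 9
Reactants: 11 methyl 3-[(3S)-4-[(tert-butyldiphenylsilyl)oxy]-3-methylbutyl]-4-hydroxy-5-(3-methylbut-2-en-1-yl)benzoate
Product: 12 methyl 4-(allyloxy)-3-[(3S)-4-[(tert-butyldiphenylsilyl)oxy]-3-methylbutyl]-5-(3-methylbut-2-en-1-yl)benzoate
Conditions: allyl bromide, K2CO3, DMF, 50 °C
Reagents that add atoms: allyl bromide, BrCC=C
Why: Williamson etherification of the hindered phenol is placed after the coupling, so that this allyl ether does not meet zerovalent palladium until the last step.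

Step 10
Reactants: 12 methyl 4-(allyloxy)-3-[(3S)-4-[(tert-butyldiphenylsilyl)oxy]-3-methylbutyl]-5-(3-methylbut-2-en-1-yl)benzoate
Product: 13 4-(allyloxy)-3-[(3S)-4-[(tert-butyldiphenylsilyl)oxy]-3-methylbutyl]-5-(3-methylbut-2-en-1-yl)benzoic acid
Conditions: LiOH·H2O, THF/MeOH/H2O, 50 °C; then 1 M HCl to pH 3, 0 °C
Reagents that add atoms: lithium hydroxide, [Li+].[OH-]
Why: Saponification of the unhindered benzoate should leave the silyl ether, the allyl ether and the prenyl group intact, the acidification being cold and brief.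

Step 11
Reactants: 13 4-(allyloxy)-3-[(3S)-4-[(tert-butyldiphenylsilyl)oxy]-3-methylbutyl]-5-(3-methylbut-2-en-1-yl)benzoic acid; 14 methyl methoxyacetate
Product: 17 methyl 3-{4-(allyloxy)-3-[(3S)-4-[(tert-butyldiphenylsilyl)oxy]-3-methylbutyl]-5-(3-methylbut-2-en-1-yl)phenyl}-2-methoxy-3-oxopropanoate (both C2 epimers), via aroyl chloride 15 (not isolated), via lithium enolate 16 (not isolated)
Conditions: 13, 1-chloro-N,N,2-trimethylprop-1-en-1-amine (1.05 equiv), CH2Cl2, 0 °C to rt, evaporate; separately 14 (2.5 equiv), LiN(i-Pr)2 (2.4 equiv), THF, −78 °C; add 15 in THF, −78 to −40 °C; aq. NH4Cl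
Reagents that add atoms: none
Why: This is a Claisen-type C-acylation of a lithium ester enolate by an acid chloride; the chloride is made with the α-chloroenamine so that no HCl can add to the prenyl alkene, the enolate is in excess because the product is deprotonated as it forms, and the C2 epimers converge in the next step.

Step 12
Reactants: 17 methyl 3-{4-(allyloxy)-3-[(3S)-4-[(tert-butyldiphenylsilyl)oxy]-3-methylbutyl]-5-(3-methylbut-2-en-1-yl)phenyl}-2-methoxy-3-oxopropanoate
Product: 19 methyl (2E)-3-{4-(allyloxy)-3-[(3S)-4-[(tert-butyldiphenylsilyl)oxy]-3-methylbutyl]-5-(3-methylbut-2-en-1-yl)phenyl}-2-methoxy-3-{[(trifluoromethyl)sulfonyl]oxy}prop-2-enoate, via sodium enolate 18 (not isolated)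
Conditions: NaH, Et2O, 0 °C; then Tf2O, −78 to 0 °C
Reagents that add atoms: trifluoromethanesulfonic anhydride, O=S(=O)(OS(=O)(=O)C(F)(F)F)C(F)(F)F
Why: O-sulfonylation of the β-ketoester enolate, in which sodium bridges the enolate oxygen and the ester carbonyl, should place the triflate cis to the ester, which is the (E)-enol triflate.

**Ring A phenol (fragment 3)**

Step 13
Reactants: 20 methyl 3,5-dihydroxy-4-methoxybenzoate
Product: 21 methyl 4-methoxy-3,5-bis(prop-2-en-1-yloxy)benzoate
Conditions: allyl bromide (2.5 equiv), K2CO3, DMF, 60 °C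
Reagents that add atoms: allyl bromide, BrCC=C
Why: Double Williamson etherification of the two equivalent phenols keeps the ring mirror-symmetric.

Step 14
Reactants: 21 methyl 4-methoxy-3,5-bis(prop-2-en-1-yloxy)benzoate
Product: 22 [4-methoxy-3,5-bis(prop-2-en-1-yloxy)phenyl]methanol
Conditions: i-Bu2AlH (2.5 equiv), CH2Cl2, −78 to 0 °C; aqueous potassium sodium tartrate work-up
Reagents that add atoms: none
Why: Aluminium hydride reduction of the benzoate to the benzylic alcohol leaves aryl allyl ethers untouched.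

Step 15
Reactants: 22 [4-methoxy-3,5-bis(prop-2-en-1-yloxy)phenyl]methanol
Product: 23 4-methoxy-3,5-bis(prop-2-en-1-yloxy)benzaldehyde
Conditions: MnO2 (10 equiv), CH2Cl2, rt
Reagents that add atoms: none
Why: Manganese dioxide oxidation of a benzylic alcohol stops at the aldehyde and does not touch the allyl ethers.

Step 16
Reactants: 23 4-methoxy-3,5-bis(prop-2-en-1-yloxy)benzaldehyde
Product: 25 4-methoxy-3,5-bis(prop-2-en-1-yloxy)phenol, via aryl formate 24 (not isolated)
Conditions: 30% aq. H2O2 (1.3 equiv), H2SO4 (cat.), MeOH, rt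
Reagents that add atoms: hydrogen peroxide, OO
Why: In this acid-catalysed Dakin (Baeyer–Villiger-type) oxidation the hydroperoxide adduct of the electron-rich aldehyde rearranges by aryl migration to the formate, which methanol cleaves, and H2O2 with acid does not epoxidise unactivated allyl alkenes.

**Assembly and end game**

Step 17
Reactants: 19 methyl (2E)-3-{4-(allyloxy)-3-[(3S)-4-[(tert-butyldiphenylsilyl)oxy]-3-methylbutyl]-5-(3-methylbut-2-en-1-yl)phenyl}-2-methoxy-3-{[(trifluoromethyl)sulfonyl]oxy}prop-2-enoate; 25 4-methoxy-3,5-bis(prop-2-en-1-yloxy)phenol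
Product: 26 methyl (2E)-3-[3,5-bis(allyloxy)-4-methoxyphenoxy]-3-{4-(allyloxy)-3-[(3S)-4-[(tert-butyldiphenylsilyl)oxy]-3-methylbutyl]-5-(3-methylbut-2-en-1-yl)phenyl}-2-methoxyprop-2-enoate
Conditions: 25 (1.2 equiv), Cs2CO3 (1.5 equiv), DMF, rt to 40 °C
Reagents that add atoms: none
Why: In this nucleophilic vinylic substitution (addition–elimination) the phenoxide adds to C3 of the β-sulfonyloxyacrylate and the resulting ester enolate expels triflate, expected with retention so that the aryloxy group stays cis to the ester; elimination to an alkyne is impossible because C2 bears no hydrogen.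

Step 18
Reactants: 26 methyl (2E)-3-[3,5-bis(allyloxy)-4-methoxyphenoxy]-3-{4-(allyloxy)-3-[(3S)-4-[(tert-butyldiphenylsilyl)oxy]-3-methylbutyl]-5-(3-methylbut-2-en-1-yl)phenyl}-2-methoxyprop-2-enoate
Product: 27 (2E)-3-[3,5-bis(allyloxy)-4-methoxyphenoxy]-3-{4-(allyloxy)-3-[(3S)-4-[(tert-butyldiphenylsilyl)oxy]-3-methylbutyl]-5-(3-methylbut-2-en-1-yl)phenyl}-2-methoxyprop-2-enoic acid
Conditions: LiOH·H2O (5 equiv), THF/MeOH/H2O, 40 °C; then 1 M HCl to pH 4, 0 °C, immediate extraction
Reagents that add atoms: lithium hydroxide, [Li+].[OH-]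
Why: Saponification of β-aryloxycinnamic esters is established, the fully substituted C3 is shielded from conjugate attack by hydroxide, and the cold, brief acidification should spare the aryl enol ether.

Step 19
Reactants: 27 (2E)-3-[3,5-bis(allyloxy)-4-methoxyphenoxy]-3-{4-(allyloxy)-3-[(3S)-4-[(tert-butyldiphenylsilyl)oxy]-3-methylbutyl]-5-(3-methylbut-2-en-1-yl)phenyl}-2-methoxyprop-2-enoic acid
Product: 29 5,7-bis(allyloxy)-2-{4-(allyloxy)-3-[(3S)-4-[(tert-butyldiphenylsilyl)oxy]-3-methylbutyl]-5-(3-methylbut-2-en-1-yl)phenyl}-3,6-dimethoxy-4H-chromen-4-one, via mixed trifluoroacetic anhydride 28 (not isolated)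
Conditions: (CF3CO)2O (2.0 equiv), 2,6-di-tert-butylpyridine (3.0 equiv), CH2Cl2, 0 °C to rt
Reagents that add atoms: none
Why: Trifluoroacetic anhydride converts the acid into acyl trifluoroacetate 28, whose acyl carbon is attacked by the aryloxy-ring carbon ortho to the ether oxygen (the future C4a) to give a Wheland intermediate that loses its proton to the hindered pyridine, forming C4–C4a and the pyranone. The closest known reaction type is the acid-mediated intramolecular Friedel–Crafts acylation of 3-aryloxyacrylic acids to chromones and flavones, run here under the mixed-anhydride conditions used to acylate phloroglucinol ethers. Ring C closes in a six-membered mode that is exo with respect to the acyl C=O and has the arene C4a=C8a bond inside the new ring; no stereocentre is formed. The step needs regioselectivity between the two ortho carbons of ring A, and the mirror symmetry of the 3,5-bis(allyloxy)-4-methoxyphenoxy unit (ether oxygen para to the methoxy group) makes them identical, so only the 5,6,7-oxygenated chromone can arise. It also needs ring A to win over the ortho carbons of ring B (indenone formation), which the (E)-geometry (acyl group cis to the aryloxy group) and the ortho/para dialkoxy activation of C4a should secure, any (Z)-isomer being expected to equilibrate through protonation at C2 of this donor-substituted alkene. The weakly acidic medium without a Lewis acid is chosen so that the prenyl alkene, the three allyl ethers and the silyl ether are spared.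

Step 20
Reactants: 29 5,7-bis(allyloxy)-2-{4-(allyloxy)-3-[(3S)-4-[(tert-butyldiphenylsilyl)oxy]-3-methylbutyl]-5-(3-methylbut-2-en-1-yl)phenyl}-3,6-dimethoxy-4H-chromen-4-one
Product: 30 5,7-bis(allyloxy)-2-{4-(allyloxy)-3-[(3S)-4-hydroxy-3-methylbutyl]-5-(3-methylbut-2-en-1-yl)phenyl}-3,6-dimethoxy-4H-chromen-4-one
Conditions: Bu4NF (1.5 equiv), AcOH (1.5 equiv), THF, rt
Reagents that add atoms: none
Why: Fluoride-mediated desilylation, buffered with acetic acid, is run while all phenols are still allylated, so no phenoxide is exposed to basic fluoride.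

Step 21
Reactants: 30 5,7-bis(allyloxy)-2-{4-(allyloxy)-3-[(3S)-4-hydroxy-3-methylbutyl]-5-(3-methylbut-2-en-1-yl)phenyl}-3,6-dimethoxy-4H-chromen-4-one
Product: 31 5,7-dihydroxy-2-{4-hydroxy-3-[(3S)-4-hydroxy-3-methylbutyl]-5-(3-methylbut-2-en-1-yl)phenyl}-3,6-dimethoxy-4H-chromen-4-one
Conditions: Pd(PPh3)4 (10 mol%), morpholine (15 equiv), THF, rt, argon
Reagents that add atoms: none
Why: In this Tsuji–Trost-type deallylation zerovalent palladium ionises each aryl allyl ether to a π-allylpalladium species that morpholine intercepts, while the prenyl group, the chromone, the methyl ethers and the primary alcohol are inert.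

**Compound list**

1 | methyl (2R)-3-hydroxy-2-methylpropanoate | COC(=O)[C@H](C)CO | starting material
2 | methyl (2R)-3-[(tert-butyldiphenylsilyl)oxy]-2-methylpropanoate | COC(=O)[C@H](C)CO[Si](c1ccccc1)(c1ccccc1)C(C)(C)C | intermediate
3 | (2S)-3-[(tert-butyldiphenylsilyl)oxy]-2-methylpropan-1-ol | OC[C@H](C)CO[Si](c1ccccc1)(c1ccccc1)C(C)(C)C | intermediate
4 | (2R)-3-[(tert-butyldiphenylsilyl)oxy]-2-methylpropanal | O=C[C@H](C)CO[Si](c1ccccc1)(c1ccccc1)C(C)(C)C | intermediate
5 | tert-butyl{[(2S)-2-methylbut-3-en-1-yl]oxy}diphenylsilane | C=C[C@H](C)CO[Si](c1ccccc1)(c1ccccc1)C(C)(C)C | intermediate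
6 | methyl 3-bromo-4-hydroxybenzoate | COC(=O)c1ccc(O)c(Br)c1 | starting material
7 | methyl 3-bromo-4-(prop-2-en-1-yloxy)benzoate | COC(=O)c1ccc(OCC=C)c(Br)c1 | intermediate
8 | methyl 3-bromo-4-hydroxy-5-(prop-2-en-1-yl)benzoate | COC(=O)c1cc(Br)c(O)c(CC=C)c1 | intermediate
9 | methyl 3-bromo-4-hydroxy-5-(3-methylbut-2-en-1-yl)benzoate | COC(=O)c1cc(Br)c(O)c(CC=C(C)C)c1 | intermediate
10 | 9-{(3S)-4-[(tert-butyldiphenylsilyl)oxy]-3-methylbutyl}-9-borabicyclo[3.3.1]nonane | B1(CC[C@H](C)CO[Si](c3ccccc3)(c3ccccc3)C(C)(C)C)C2CCCC1CCC2 | intermediate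
11 | methyl 3-[(3S)-4-[(tert-butyldiphenylsilyl)oxy]-3-methylbutyl]-4-hydroxy-5-(3-methylbut-2-en-1-yl)benzoate | COC(=O)c1cc(CC=C(C)C)c(O)c(CC[C@H](C)CO[Si](c2ccccc2)(c2ccccc2)C(C)(C)C)c1 | intermediate
12 | methyl 4-(allyloxy)-3-[(3S)-4-[(tert-butyldiphenylsilyl)oxy]-3-methylbutyl]-5-(3-methylbut-2-en-1-yl)benzoate | COC(=O)c1cc(CC=C(C)C)c(OCC=C)c(CC[C@H](C)CO[Si](c2ccccc2)(c2ccccc2)C(C)(C)C)c1 | intermediate
13 | 4-(allyloxy)-3-[(3S)-4-[(tert-butyldiphenylsilyl)oxy]-3-methylbutyl]-5-(3-methylbut-2-en-1-yl)benzoic acid | OC(=O)c1cc(CC=C(C)C)c(OCC=C)c(CC[C@H](C)CO[Si](c2ccccc2)(c2ccccc2)C(C)(C)C)c1 | intermediate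
14 | methyl methoxyacetate | COCC(=O)OC | starting material
15 | 4-(allyloxy)-3-[(3S)-4-[(tert-butyldiphenylsilyl)oxy]-3-methylbutyl]-5-(3-methylbut-2-en-1-yl)benzoyl chloride | ClC(=O)c1cc(CC=C(C)C)c(OCC=C)c(CC[C@H](C)CO[Si](c2ccccc2)(c2ccccc2)C(C)(C)C)c1 | intermediate
16 | lithium 1,2-dimethoxyethen-1-olate (lithium enolate of 14) | [Li+].[O-]C(OC)=COC | intermediate
17 | methyl 3-{4-(allyloxy)-3-[(3S)-4-[(tert-butyldiphenylsilyl)oxy]-3-methylbutyl]-5-(3-methylbut-2-en-1-yl)phenyl}-2-methoxy-3-oxopropanoate (both C2 epimers) | COC(=O)C(OC)C(=O)c1cc(CC=C(C)C)c(OCC=C)c(CC[C@H](C)CO[Si](c2ccccc2)(c2ccccc2)C(C)(C)C)c1 | intermediate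
18 | sodium enolate of 17 (enolate oxygen cis to the ester) | [Na+].COC(=O)/C(OC)=C(\[O-])c1cc(CC=C(C)C)c(OCC=C)c(CC[C@H](C)CO[Si](c2ccccc2)(c2ccccc2)C(C)(C)C)c1 | intermediate
19 | methyl (2E)-3-{4-(allyloxy)-3-[(3S)-4-[(tert-butyldiphenylsilyl)oxy]-3-methylbutyl]-5-(3-methylbut-2-en-1-yl)phenyl}-2-methoxy-3-{[(trifluoromethyl)sulfonyl]oxy}prop-2-enoate | COC(=O)/C(OC)=C(\OS(=O)(=O)C(F)(F)F)c1cc(CC=C(C)C)c(OCC=C)c(CC[C@H](C)CO[Si](c2ccccc2)(c2ccccc2)C(C)(C)C)c1 | intermediate
20 | methyl 3,5-dihydroxy-4-methoxybenzoate | COC(=O)c1cc(O)c(OC)c(O)c1 | starting material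
21 | methyl 4-methoxy-3,5-bis(prop-2-en-1-yloxy)benzoate | COC(=O)c1cc(OCC=C)c(OC)c(OCC=C)c1 | intermediate
22 | [4-methoxy-3,5-bis(prop-2-en-1-yloxy)phenyl]methanol | OCc1cc(OCC=C)c(OC)c(OCC=C)c1 | intermediate
23 | 4-methoxy-3,5-bis(prop-2-en-1-yloxy)benzaldehyde | O=Cc1cc(OCC=C)c(OC)c(OCC=C)c1 | intermediate
24 | 4-methoxy-3,5-bis(prop-2-en-1-yloxy)phenyl formate | O=COc1cc(OCC=C)c(OC)c(OCC=C)c1 | intermediate
25 | 4-methoxy-3,5-bis(prop-2-en-1-yloxy)phenol | Oc1cc(OCC=C)c(OC)c(OCC=C)c1 | intermediate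
26 | methyl (2E)-3-[3,5-bis(allyloxy)-4-methoxyphenoxy]-3-{4-(allyloxy)-3-[(3S)-4-[(tert-butyldiphenylsilyl)oxy]-3-methylbutyl]-5-(3-methylbut-2-en-1-yl)phenyl}-2-methoxyprop-2-enoate | COC(=O)/C(OC)=C(\Oc1cc(OCC=C)c(OC)c(OCC=C)c1)c1cc(CC=C(C)C)c(OCC=C)c(CC[C@H](C)CO[Si](c2ccccc2)(c2ccccc2)C(C)(C)C)c1 | intermediate
27 | (2E)-3-[3,5-bis(allyloxy)-4-methoxyphenoxy]-3-{4-(allyloxy)-3-[(3S)-4-[(tert-butyldiphenylsilyl)oxy]-3-methylbutyl]-5-(3-methylbut-2-en-1-yl)phenyl}-2-methoxyprop-2-enoic acid | OC(=O)/C(OC)=C(\Oc1cc(OCC=C)c(OC)c(OCC=C)c1)c1cc(CC=C(C)C)c(OCC=C)c(CC[C@H](C)CO[Si](c2ccccc2)(c2ccccc2)C(C)(C)C)c1 | intermediate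
28 | (2E)-3-[3,5-bis(allyloxy)-4-methoxyphenoxy]-3-{4-(allyloxy)-3-[(3S)-4-[(tert-butyldiphenylsilyl)oxy]-3-methylbutyl]-5-(3-methylbut-2-en-1-yl)phenyl}-2-methoxyprop-2-enoic trifluoroacetic anhydride | O=C(OC(=O)C(F)(F)F)/C(OC)=C(\Oc1cc(OCC=C)c(OC)c(OCC=C)c1)c1cc(CC=C(C)C)c(OCC=C)c(CC[C@H](C)CO[Si](c2ccccc2)(c2ccccc2)C(C)(C)C)c1 | intermediate
29 | 5,7-bis(allyloxy)-2-{4-(allyloxy)-3-[(3S)-4-[(tert-butyldiphenylsilyl)oxy]-3-methylbutyl]-5-(3-methylbut-2-en-1-yl)phenyl}-3,6-dimethoxy-4H-chromen-4-one | COc1c(OCC=C)cc2oc(-c3cc(CC=C(C)C)c(OCC=C)c(CC[C@H](C)CO[Si](c4ccccc4)(c4ccccc4)C(C)(C)C)c3)c(OC)c(=O)c2c1OCC=C | intermediate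
30 | 5,7-bis(allyloxy)-2-{4-(allyloxy)-3-[(3S)-4-hydroxy-3-methylbutyl]-5-(3-methylbut-2-en-1-yl)phenyl}-3,6-dimethoxy-4H-chromen-4-one | COc1c(OCC=C)cc2oc(-c3cc(CC=C(C)C)c(OCC=C)c(CC[C@H](C)CO)c3)c(OC)c(=O)c2c1OCC=C | intermediate
31 | 5,7-dihydroxy-2-{4-hydroxy-3-[(3S)-4-hydroxy-3-methylbutyl]-5-(3-methylbut-2-en-1-yl)phenyl}-3,6-dimethoxy-4H-chromen-4-one | COc1c(O)cc2oc(-c3cc(CC=C(C)C)c(O)c(CC[C@H](C)CO)c3)c(OC)c(=O)c2c1O | target

**Step count**

Total: 21 steps. Longest linear sequence: 14 steps (1 to 31 through steps 1–4, 8–12 and 17–21).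

**Steps most likely to fail**

Step 19. The donor-substituted acyl trifluoroacetate may be too weak an electrophile under buffered conditions, so that acylation stalls. The acyl group may also close onto ring B, or the alkene may not reach the (E)-geometry, and liberated acid may then attack the prenyl and allyl groups. The fallback inverts the polarity of the C4–C4a bond formation; it sets out from phenol 25 (with triflate 19) and returns at flavone 29. Phenol 25 would be mono-iodinated with N-iodosuccinimide (CH2Cl2, 0 °C) at one of its two equivalent ortho carbons to give 3,5-bis(allyloxy)-2-iodo-4-methoxyphenol F1. Its cesium salt would displace the triflate of 19 as in step 17 to give methyl (2E)-3-[3,5-bis(allyloxy)-2-iodo-4-methoxyphenoxy]-3-{4-(allyloxy)-3-[(3S)-4-[(tert-butyldiphenylsilyl)oxy]-3-methylbutyl]-5-(3-methylbut-2-en-1-yl)phenyl}-2-methoxyprop-2-enoate F2. Iodine–magnesium exchange with i-PrMgCl·LiCl (1.05 equiv, THF, −40 to 0 °C) would then give an arylmagnesium species that attacks the neighbouring methyl ester and expels methoxide (Parham-type anionic cyclisation), forming 29 directly.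

Step 17. The phenoxide may attack sulfur instead of C3 (triflyl transfer, returning the ketoester enolate), and the alkene geometry may erode through a long-lived carbanion. The fallback replaces the sulfonate by a leaving group with no electrophilic heteroatom; it sets out from ketoester 17 and returns at ester 26. Appel-type chlorination of the enol of 17 (Ph3P, CCl4, MeCN, rt to 50 °C) would give methyl 3-{4-(allyloxy)-3-[(3S)-4-[(tert-butyldiphenylsilyl)oxy]-3-methylbutyl]-5-(3-methylbut-2-en-1-yl)phenyl}-3-chloro-2-methoxyprop-2-enoate F3 as a mixture of alkene isomers. The cesium salt of 25 (Cs2CO3, DMF, 60 °C) would displace chloride in the classical β-chlorocinnamate to β-aryloxycinnamate manner to give 26. The geometric isomers would be separated, or carried on and left to equilibrate under the conditions of step 19.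

Step 8. Oxidative addition into the electron-rich bromophenoxide may be slow, leaving the alkylborane to undergo protodeboronation or β-hydride elimination, and hydrodebromination may compete. The fallback makes the aryl–alkyl bond by olefination and hydrogenation before any alkene is on the ring; it sets out from alcohol 3 and returns at phenol 11.
- Alcohol 3 would be converted (I2, Ph3P, imidazole, CH2Cl2) into tert-butyl{[(2R)-3-iodo-2-methylpropyl]oxy}diphenylsilane F4, and then (Ph3P, MeCN, 85 °C) into {(2R)-3-[(tert-butyldiphenylsilyl)oxy]-2-methylpropyl}triphenylphosphonium iodide F5.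
- Purchased methyl 3-formyl-4-hydroxybenzoate F6 would be benzylated (BnBr, K2CO3, DMF) to methyl 4-(benzyloxy)-3-formylbenzoate F7.
- Wittig reaction of the ylide from F5 (NaN(SiMe3)2, THF, −78 °C to rt) with F7 would give methyl 4-(benzyloxy)-3-{(1Z,3S)-4-[(tert-butyldiphenylsilyl)oxy]-3-methylbut-1-en-1-yl}benzoate F8; the stereocentre is β to phosphorus and cannot epimerise.
- Hydrogenation (H2, Pd/C, EtOAc) would saturate the alkene and remove the benzyl group to give methyl 3-[(3S)-4-[(tert-butyldiphenylsilyl)oxy]-3-methylbutyl]-4-hydroxybenzoate F9.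
- O-Allylation as in step 5 would give methyl 4-(allyloxy)-3-[(3S)-4-[(tert-butyldiphenylsilyl)oxy]-3-methylbutyl]benzoate F10, and Claisen rearrangement as in step 6 would give methyl 3-[(3S)-4-[(tert-butyldiphenylsilyl)oxy]-3-methylbutyl]-4-hydroxy-5-(prop-2-en-1-yl)benzoate F11.
- Cross-metathesis of F11 with 2-methylbut-2-ene as in step 7 would give 11.

**Further compounds**

F1 | step 19 | 3,5-bis(allyloxy)-2-iodo-4-methoxyphenol | Oc1cc(OCC=C)c(OC)c(OCC=C)c1I
F2 | step 19 | methyl (2E)-3-[3,5-bis(allyloxy)-2-iodo-4-methoxyphenoxy]-3-{4-(allyloxy)-3-[(3S)-4-[(tert-butyldiphenylsilyl)oxy]-3-methylbutyl]-5-(3-methylbut-2-en-1-yl)phenyl}-2-methoxyprop-2-enoate | COC(=O)/C(OC)=C(\Oc1cc(OCC=C)c(OC)c(OCC=C)c1I)c1cc(CC=C(C)C)c(OCC=C)c(CC[C@H](C)CO[Si](c2ccccc2)(c2ccccc2)C(C)(C)C)c1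
F3 | step 17 | methyl 3-{4-(allyloxy)-3-[(3S)-4-[(tert-butyldiphenylsilyl)oxy]-3-methylbutyl]-5-(3-methylbut-2-en-1-yl)phenyl}-3-chloro-2-methoxyprop-2-enoate (alkene isomers) | COC(=O)C(OC)=C(Cl)c1cc(CC=C(C)C)c(OCC=C)c(CC[C@H](C)CO[Si](c2ccccc2)(c2ccccc2)C(C)(C)C)c1
F4 | step 8 | tert-butyl{[(2R)-3-iodo-2-methylpropyl]oxy}diphenylsilane | IC[C@H](C)CO[Si](c1ccccc1)(c1ccccc1)C(C)(C)C
F5 | step 8 | {(2R)-3-[(tert-butyldiphenylsilyl)oxy]-2-methylpropyl}triphenylphosphonium iodide | [I-].c1ccccc1[P+](c1ccccc1)(c1ccccc1)C[C@H](C)CO[Si](c1ccccc1)(c1ccccc1)C(C)(C)C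
F6 | step 8 | methyl 3-formyl-4-hydroxybenzoate (purchased) | COC(=O)c1ccc(O)c(C=O)c1
F7 | step 8 | methyl 4-(benzyloxy)-3-formylbenzoate | COC(=O)c1ccc(OCc2ccccc2)c(C=O)c1
F8 | step 8 | methyl 4-(benzyloxy)-3-{(1Z,3S)-4-[(tert-butyldiphenylsilyl)oxy]-3-methylbut-1-en-1-yl}benzoate | COC(=O)c1ccc(OCc2ccccc2)c(/C=C\[C@H](C)CO[Si](c2ccccc2)(c2ccccc2)C(C)(C)C)c1
F9 | step 8 | methyl 3-[(3S)-4-[(tert-butyldiphenylsilyl)oxy]-3-methylbutyl]-4-hydroxybenzoate | COC(=O)c1ccc(O)c(CC[C@H](C)CO[Si](c2ccccc2)(c2ccccc2)C(C)(C)C)c1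
F10 | step 8 | methyl 4-(allyloxy)-3-[(3S)-4-[(tert-butyldiphenylsilyl)oxy]-3-methylbutyl]benzoate | COC(=O)c1ccc(OCC=C)c(CC[C@H](C)CO[Si](c2ccccc2)(c2ccccc2)C(C)(C)C)c1
F11 | step 8 | methyl 3-[(3S)-4-[(tert-butyldiphenylsilyl)oxy]-3-methylbutyl]-4-hydroxy-5-(prop-2-en-1-yl)benzoate | COC(=O)c1cc(CC=C)c(O)c(CC[C@H](C)CO[Si](c2ccccc2)(c2ccccc2)C(C)(C)C)c1
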